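**Assumption:** The target has no stereocentre and is achiral, so there is no enantiomer to control. All compounds are drawn in one enol tautomer (the target in the tautomer of the given SMILES). The CH(CH3) centres of 7 and 9 (and of F2, F4) are enolisable, racemic and of no consequence.

## Retrosynthetic overview

1. Cut both bonds to the bridging CH2: butyrylfilicinic acid + acylresorcinol + one C1 unit (an aminal), joined through an o-quinone methide.
2. Filicinic ring (ring A, formed first): tetraketide-type Claisen closure C6→C1 of a 3,5,7-trioxo ester that already carries the gem-dimethyl group, assembled in the same flask from heptane-2,4-dione dianion and diethyl dimethylmalonate.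
3. Aromatic ring (ring B, formed second): orsellinate-type aldol closure C7→C2 of a C-methylated 2,4,6,8-tetraketone, built by two terminal acylations of 3-methylpentane-2,4-dione.
4. Neither ring is bought; both come from open-chain poly-β-carbonyl chains. Convergent, 1 + 2 + 1 steps.

## Route

**Step 1**
Reactants: 1 heptane-2,4-dione; 2 diethyl 2,2-dimethylpropanedioate
Product: 4 2-butanoyl-3,5-dihydroxy-4,4-dimethylcyclohexa-2,5-dien-1-one (butyrylfilicinic acid), via triketo ester 3 (not isolated)
Conditions: LDA (3.1 equiv, commercial solution), THF, 0 °C; 2 (1.0 equiv), 0 °C → reflux; 2 M HCl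
Reagents that add atoms: none
Why: Proposed new method: the 1,3-dianion of 1 (formed at CH3 in preference to the propyl CH2) is C-acylated by one ester group of the non-enolisable diester 2 (closest known type: ester acylation of β-diketone dianions to 1,3,5-triketones), and the polyanion of 3 can close only by the polyketide-synthase-type Claisen (Dieckmann) attack of C6 on the C1 ester because C2 is quaternary (closest known types: base-mediated Claisen cyclisation of 3,5,7-trioxoalkanoates to acylphloroglucinols, and the double acyl transfer of dialkylmalonates in barbiturate synthesis), with the stabilised triketone anion of 4 as the driving force; no stereocentre is formed.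

**Step 2**
Reactants: 5 3-methylpentane-2,4-dione; 6 methyl butanoate
Product: 7 3-methylnonane-2,4,6-trione
Conditions: 5 (2.0 equiv), LDA (4.0 equiv), THF, 0 °C; 6 (1.0 equiv), 0 °C → rt; 1 M HCl (second equivalent of dianion acts as base, 5 recovered)
Reagents that add atoms: none
Why: Claisen-type acylation of the 1,3-dianion of a β-diketone at its terminal methyl by an ester, the symmetry of 5 making the site unambiguous; the CH(CH3) centre is enolisable and racemic.

**Step 3**
Reactants: 7 3-methylnonane-2,4,6-trione; 8 N-methoxy-N-methylacetamide
Product: 10 1-(2,4-dihydroxy-3,6-dimethylphenyl)butan-1-one, via tetraketone 9 (not isolated)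
Conditions: LDA (3.2 equiv), THF, 0 °C; 8 (1.1 equiv), 0 °C → rt; cold 1 M HCl; crude in MeOH/aq. NaHCO3 buffer (pH 8.5), 25 °C
Reagents that add atoms: none
Why: Weinreb-amide acylation of the triketone trianion at its terminal CH3 (the chelated tetrahedral adduct prevents over-reaction) gives 9, and its buffered intramolecular aldol condensation in the orsellinate mode (C7 onto the less hindered, more electrophilic methyl ketone C2), then dehydration and enolisation, gives the benzene ring; the CH(CH3) centre becomes an sp2 ring carbon.

**Step 4**
Reactants: 10 1-(2,4-dihydroxy-3,6-dimethylphenyl)butan-1-one; 11 N,N,N',N'-tetramethylmethanediamine; 4 butyrylfilicinic acid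
Product: 14 2-butanoyl-6-[(3-butanoyl-4,6-dihydroxy-2,5-dimethylphenyl)methyl]-3,5-dihydroxy-4,4-dimethylcyclohexa-2,5-dien-1-one (target), via Mannich base 12 (not isolated), via quinone methide 13 (not isolated)
Conditions: 11 (1.0 equiv), 1,4-dioxane, 60 °C, N2 sweep; then 4 (1.1 equiv), 100 °C; 1 M HCl wash
Reagents that add atoms: none
Why: Phenolic Mannich aminomethylation at the only free ring position of 10 gives 12, which on heating with the acidic triketone 4 loses dimethylamine to the o-quinone methide 13, trapped by Michael addition of the single nucleophilic ring carbon of 4 (deaminative C-alkylation by a Mannich base); 10 is fully consumed before 4 is added, so neither symmetrical dimer can form, and no stereocentre is created.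

## Compound list

1 | heptane-2,4-dione | CCCC(=O)CC(C)=O | starting material
2 | diethyl 2,2-dimethylpropanedioate (diethyl dimethylmalonate) | CCOC(=O)C(C)(C)C(=O)OCC | starting material
3 | ethyl 2,2-dimethyl-3,5,7-trioxodecanoate | CCCC(=O)CC(=O)CC(=O)C(C)(C)C(=O)OCC | intermediate
4 | 2-butanoyl-3,5-dihydroxy-4,4-dimethylcyclohexa-2,5-dien-1-one (butyrylfilicinic acid) | CCCC(=O)C1=C(O)C(C)(C)C(O)=CC1=O | intermediate
5 | 3-methylpentane-2,4-dione | CC(=O)C(C)C(C)=O | starting material
6 | methyl butanoate | CCCC(=O)OC | starting material
7 | 3-methylnonane-2,4,6-trione (racemic, enolisable) | CCCC(=O)CC(=O)C(C)C(C)=O | intermediate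
8 | N-methoxy-N-methylacetamide | CC(=O)N(C)OC | starting material
9 | 5-methylundecane-2,4,6,8-tetraone (racemic, enolisable) | CCCC(=O)CC(=O)C(C)C(=O)CC(C)=O | intermediate
10 | 1-(2,4-dihydroxy-3,6-dimethylphenyl)butan-1-one | CCCC(=O)c1c(C)cc(O)c(C)c1O | intermediate
11 | N,N,N',N'-tetramethylmethanediamine | CN(C)CN(C)C | starting material
12 | 1-{5-[(dimethylamino)methyl]-2,4-dihydroxy-3,6-dimethylphenyl}butan-1-one | CCCC(=O)c1c(C)c(CN(C)C)c(O)c(C)c1O | intermediate
13 | 4-butanoyl-3-hydroxy-2,5-dimethyl-6-methylidenecyclohexa-2,4-dien-1-one | CCCC(=O)C1=C(C)C(=C)C(=O)C(C)=C1O | intermediate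
14 | 2-butanoyl-6-[(3-butanoyl-4,6-dihydroxy-2,5-dimethylphenyl)methyl]-3,5-dihydroxy-4,4-dimethylcyclohexa-2,5-dien-1-one | CCCC(=O)C1=C(O)C(C)(C)C(O)=C(Cc2c(C)c(C(=O)CCC)c(O)c(C)c2O)C1=O | target

## Step count and risks

Total steps: 4. Longest linear sequence: 3 (5 → 7 → 10 → 14).

**Step 1 (one-flask acylation/Claisen closure).** The risks are partial dianion formation at the propyl CH2, which would give the isomeric 2-acetyl-6-ethyl triketone, and a sluggish closure onto the hindered ester. The fallback sets out from 2 and comes back at 4. Compound 2 is condensed with the dianion of ethyl acetoacetate (NaH then n-BuLi, THF, 0 °C → reflux), which has only one γ-carbanion site, to give diethyl 2,2-dimethyl-3,5-dioxoheptanedioate F1. F1 Dieckmann-cyclises in the same flask to ethyl 3,3-dimethyl-2,4,6-trioxocyclohexane-1-carboxylate F2. Hydrolysis and decarboxylation (aq. HCl/AcOH, reflux) give 2,2-dimethylcyclohexane-1,3,5-trione F3 (filicinic acid). C-acylation of F3 with butanoyl chloride/AlCl3, at either of its two equivalent CH2 groups, gives 4. The acyl chain is thus attached after, not before, ring closure.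

**Step 3 (trianion acetylation and aldol regiochemistry).** The competing closure C3→C8 onto the propyl ketone would give 1-(2,4-dihydroxy-3-methyl-6-propylphenyl)ethanone, and trianion formation at the propyl CH2 is a further leak. I expect the methyl ketone to be favoured, but only by a modest margin, so chromatographic separation may be needed. The fallback sets out from 5 and comes back at 10. The dianion of 5 (LDA, THF, 0 °C) is acetylated with 8 to 3-methylheptane-2,4,6-trione F4. Collie-type aldol cyclisation of F4 (aq. Ba(OH)2 or KOH) through attack on the unhindered C6 carbonyl gives 2,5-dimethylbenzene-1,3-diol F5; this closure has its own minor alternative mode (4,5-dimethylresorcinol). Nencki/Friedel–Crafts acylation of F5 with butanoic acid/BF3·OEt2 (80 °C) gives 10. C4 and C6 of F5 are equivalent, so the acyl position is unambiguous.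

**Step 4 (cross-coupling through the quinone methide).** The risks are incomplete aminomethylation of the acyl-deactivated ring and reversible amine re-addition that stalls the coupling. The fallback sets out from 10 and comes back at 14. Rieche formylation of 10 (Cl2CHOMe, TiCl4, CH2Cl2, 0 °C) at its only free position gives 3-butanoyl-4,6-dihydroxy-2,5-dimethylbenzaldehyde F6. Organocatalytic reductive alkylation of 4 with F6 (L-proline cat., Hantzsch ester, EtOH, 25 °C) runs through the Knoevenagel adduct 2-butanoyl-6-[(3-butanoyl-4,6-dihydroxy-2,5-dimethylphenyl)methylidene]-3-hydroxy-4,4-dimethylcyclohex-2-ene-1,5-dione F7 (transient, E/Z not fixed). Conjugate hydride transfer to F7 gives 14. No free C1 electrophile that could bridge two molecules of 4 is ever present.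

## Further compounds

F1 | step 1 | diethyl 2,2-dimethyl-3,5-dioxoheptanedioate | CCOC(=O)CC(=O)CC(=O)C(C)(C)C(=O)OCC
F2 | step 1 | ethyl 3,3-dimethyl-2,4,6-trioxocyclohexane-1-carboxylate (racemic, enolisable) | CCOC(=O)C1C(=O)CC(=O)C(C)(C)C1=O
F3 | step 1 | 2,2-dimethylcyclohexane-1,3,5-trione (filicinic acid) | CC1(C)C(=O)CC(=O)CC1=O
F4 | step 3 | 3-methylheptane-2,4,6-trione (racemic, enolisable) | CC(=O)CC(=O)C(C)C(C)=O
F5 | step 3 | 2,5-dimethylbenzene-1,3-diol | Cc1cc(O)c(C)c(O)c1
F6 | step 4 | 3-butanoyl-4,6-dihydroxy-2,5-dimethylbenzaldehyde | CCCC(=O)c1c(C)c(C=O)c(O)c(C)c1O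
F7 | step 4 | 2-butanoyl-6-[(3-butanoyl-4,6-dihydroxy-2,5-dimethylphenyl)methylidene]-3-hydroxy-4,4-dimethylcyclohex-2-ene-1,5-dione (E/Z not fixed) | CCCC(=O)C1=C(O)C(C)(C)C(=O)C(=Cc2c(C)c(C(=O)CCC)c(O)c(C)c2O)C1=O
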